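**Retrosynthetic overview**
- Ring C (the dihydropyran) is closed last, by the bond between the benzylic CH2 (C4) and the aryl-bearing carbon (C3). The same one-pot operation sets the C3 stereocentre by asymmetric transfer hydrogenation and gives the unprotected target.
- Enabling feature: C4 sits on ring A para to the 7-OH and between O1 and the 5-OMe, so its benzylic alcohol ionises to an A-ring p-quinone methide. C3 is para to the 4'-OH of ring B, so after ring closure it can become the exocyclic carbon of a B-ring p-quinone methide. The O1–C2=C3 aryl enol ether links the two.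
- The enol ether (O1–C2 bond) comes from copper-catalysed O-vinylation of an A-ring salicylaldehyde with a B-ring (E)-vinyl iodide.
- Ring order: the 2,2-dimethylpyran on ring B first (propargyl ether Claisen/electrocyclisation), ring C last. The prenyl group enters by C-alkylation of symmetric 2,4,6-trihydroxybenzaldehyde, the OMe by late O-methylation.

Key step: step 11

Assumption: the target is the (3R) isomer as drawn; TRIP in step 11 is to be used as the enantiomer that delivers this configuration.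

TIPS = triisopropylsilyl. TRIP = 3,3'-bis(2,4,6-triisopropylphenyl)-1,1'-binaphthyl-2,2'-diyl hydrogen phosphate.

**Step 1**
Reactants: 1 2,4-dihydroxybenzaldehyde
Product: 2 2-hydroxy-4-(TIPS-oxy)benzaldehyde
Conditions: TIPSCl (1.05 equiv), imidazole, CH2Cl2, 0 °C → rt
Reagents that add atoms: chlorotriisopropylsilane, CC(C)[Si](Cl)(C(C)C)C(C)C
Why: Silylation should occur at the 4-OH only, because the 2-OH is held in a hydrogen bond to the aldehyde and is the less nucleophilic hydroxyl (chemoselective silyl ether formation).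

**Step 2**
Reactants: 2 2-hydroxy-4-(TIPS-oxy)benzaldehyde
Product: 3 2-[(2-methylbut-3-yn-2-yl)oxy]-4-(TIPS-oxy)benzaldehyde
Conditions: 3-chloro-3-methylbut-1-yne, DBU, CuCl2·2H2O (1 mol %), MeCN, 0 °C → rt
Reagents that add atoms: 3-chloro-3-methylbut-1-yne, CC(C)(Cl)C#C
Why: Copper-catalysed O-propargylation of phenols with tertiary propargylic chlorides works on hindered, hydrogen-bonded phenols where SN2 alkylation fails.

**Step 3**
Reactants: 3 2-[(2-methylbut-3-yn-2-yl)oxy]-4-(TIPS-oxy)benzaldehyde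
Product: 5 2,2-dimethyl-5-(TIPS-oxy)-2H-chromene-8-carbaldehyde, via allenylphenol 4 (not isolated)
Conditions: N,N-diethylaniline, 180 °C
Reagents that add atoms: none
Why: Aryl propargyl ether Claisen rearrangement to the only free ortho position gives allenylphenol 4, which should close to the 2H-pyran by 1,5-hydrogen shift and oxa-6π electrocyclisation (standard 2,2-dimethylchromene synthesis).

**Step 4**
Reactants: 5 2,2-dimethyl-5-(TIPS-oxy)-2H-chromene-8-carbaldehyde
Product: 6 8-[(E)-2-iodoethenyl]-2,2-dimethyl-5-(TIPS-oxy)-2H-chromene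
Conditions: CrCl2 (6 equiv), CHI3 (2 equiv), THF, 0 °C → rt
Reagents that add atoms: iodoform, IC(I)I
Why: Takai olefination converts aryl aldehydes into (E)-vinyl iodides and should tolerate the silyl ether and the pyran double bond.

**Step 5**
Reactants: 7 2,4,6-trihydroxybenzaldehyde
Product: 8 2,4,6-trihydroxy-3-(3-methylbut-2-en-1-yl)benzaldehyde
Conditions: prenyl bromide (1.0 equiv), DBU (1.0 equiv), THF, 0 °C → rt
Reagents that add atoms: 1-bromo-3-methylbut-2-ene, CC(C)=CCBr
Why: C-alkylation of the phloroglucinol-type phenoxide (C-prenylation) can give only one mono-C-prenyl isomer, because the two free ring positions are equivalent by symmetry.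

**Step 6**
Reactants: 8 2,4,6-trihydroxy-3-(3-methylbut-2-en-1-yl)benzaldehyde
Product: 9 2,6-dihydroxy-3-(3-methylbut-2-en-1-yl)-4-(TIPS-oxy)benzaldehyde
Conditions: TIPSCl (1.05 equiv), imidazole, DMF, 0 °C
Reagents that add atoms: chlorotriisopropylsilane, CC(C)[Si](Cl)(C(C)C)C(C)C
Why: The 4-OH para to the aldehyde is the only hydroxyl not engaged in a hydrogen bond to the carbonyl and should be silylated selectively.

**Step 7**
Reactants: 9 2,6-dihydroxy-3-(3-methylbut-2-en-1-yl)-4-(TIPS-oxy)benzaldehyde; 6 8-[(E)-2-iodoethenyl]-2,2-dimethyl-5-(TIPS-oxy)-2H-chromene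
Product: 10 6-{[(E)-2-(2,2-dimethyl-5-(TIPS-oxy)-2H-chromen-8-yl)ethenyl]oxy}-2-hydroxy-3-(3-methylbut-2-en-1-yl)-4-(TIPS-oxy)benzaldehyde
Conditions: CuI (10 mol %), N,N-dimethylglycine·HCl (30 mol %), Cs2CO3, 1,4-dioxane, 60 °C
Reagents that add atoms: none
Why: Ullmann-type copper-catalysed C–O coupling of phenols with vinyl iodides proceeds with retention of alkene geometry, and the hydroxyl flanked only by the aldehyde should react in preference to the one wedged between aldehyde and prenyl group.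

**Step 8**
Reactants: 10 (aryl enol ether with one free hydroxyl)
Product: 11 6-{[(E)-2-(2,2-dimethyl-5-(TIPS-oxy)-2H-chromen-8-yl)ethenyl]oxy}-2-methoxy-3-(3-methylbut-2-en-1-yl)-4-(TIPS-oxy)benzaldehyde
Conditions: MeI, K2CO3, acetone, 45 °C
Reagents that add atoms: iodomethane, CI
Why: Williamson O-methylation of the only remaining hydroxyl places the methoxy group between the formyl carbon and the prenyl group.

**Step 9**
Reactants: 11 (methoxy aldehyde)
Product: 12 [6-{[(E)-2-(2,2-dimethyl-5-(TIPS-oxy)-2H-chromen-8-yl)ethenyl]oxy}-2-methoxy-3-(3-methylbut-2-en-1-yl)-4-(TIPS-oxy)phenyl]methanol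
Conditions: NaBH4, THF/MeOH, 0 °C; work-up and chromatography on base-washed silica
Reagents that add atoms: none
Why: Borohydride reduction of the aldehyde while every phenol is still masked avoids over-reduction through a quinone methide.

**Step 10**
Reactants: 12 (bis-silyl benzylic alcohol)
Product: 13 5-{[(E)-2-(5-hydroxy-2,2-dimethyl-2H-chromen-8-yl)ethenyl]oxy}-4-(hydroxymethyl)-3-methoxy-2-(3-methylbut-2-en-1-yl)phenol
Conditions: TBAF (2.2 equiv), AcOH (2.2 equiv), THF, 0 °C; used directly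
Reagents that add atoms: none
Why: Buffered fluoride cleaves both aryl silyl ethers without ionising the benzylic alcohol or touching the enol ether.

**Step 11**
Reactants: 13 (unprotected enol ether benzylic alcohol)
Product: 17 (3R)-3-(5-hydroxy-2,2-dimethyl-2H-chromen-8-yl)-5-methoxy-6-(3-methylbut-2-en-1-yl)-3,4-dihydro-2H-chromen-7-ol, via A-ring p-quinone methide 14 (not isolated), via 4H-chromene 15 (not isolated), via B-ring p-quinone methide 16 (not isolated)
Conditions: TRIP (10 mol %, whichever enantiomer gives the 3R product), 5 Å MS, CH2Cl2 (0.01 M), −20 → 0 °C; then Hantzsch ester (diethyl 2,6-dimethyl-1,4-dihydropyridine-3,5-dicarboxylate, 1.3 equiv), 0 °C → rt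
Reagents that add atoms: none
Why: Proposed new method: the phosphoric acid should ionise the 2,4,6-trioxygenated benzylic alcohol of 13 to A-ring p-quinone methide 14, whose exocyclic methylene (C4) is attacked by C3, the nucleophilic β-carbon of the tethered aryl enol ether, in a 6-endo-trig (enol-endo) closure that rearomatises ring A; loss of the C3 proton from the resulting oxocarbenium ion gives 4H-chromene 15, and acid-catalysed vinylphenol-to-quinone-methide tautomerisation (proton to C2, made possible by the 4'-OH para to C3) gives B-ring p-quinone methide 16, which takes hydride at C3 from the Hantzsch ester. The closest known reaction types are the Brønsted acid-catalysed generation of quinone methides from hydroxybenzyl alcohols with capture by enol ethers and styrenes, and the chiral phosphoric acid/Hantzsch ester transfer hydrogenation of hydroxystyrenes and of p-quinone methides (asymmetric 1,6-reduction). The C3 stereocentre is set in the hydride transfer, within the hydrogen-bonded assembly of chiral phosphate, quinone methide carbonyl and Hantzsch ester N–H (catalyst control). The step needs regioselective ring closure at C3 and not at C2 or at the arene carbon C8, which the enol ether polarisation should secure, together with the fact that a bond from C2 would need a 5-endo-trig approach to the quinone methide. It also needs chemoselective hydride transfer, for which the hydride donor is added only after ring closure and the weak acid is expected to leave the prenyl and pyran double bonds unprotonated.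

**Compound list**
1 | 2,4-dihydroxybenzaldehyde | O=Cc1ccc(O)cc1O | starting material
2 | 2-hydroxy-4-(TIPS-oxy)benzaldehyde | O=Cc1ccc(O[Si](C(C)C)(C(C)C)C(C)C)cc1O | intermediate
3 | 2-[(2-methylbut-3-yn-2-yl)oxy]-4-(TIPS-oxy)benzaldehyde | O=Cc1ccc(O[Si](C(C)C)(C(C)C)C(C)C)cc1OC(C)(C)C#C | intermediate
4 | 2-hydroxy-3-(3-methylbuta-1,2-dien-1-yl)-4-(TIPS-oxy)benzaldehyde (allenylphenol) | O=Cc1ccc(O[Si](C(C)C)(C(C)C)C(C)C)c(C=C=C(C)C)c1O | intermediate (not isolated)
5 | 2,2-dimethyl-5-(TIPS-oxy)-2H-chromene-8-carbaldehyde | O=Cc1ccc(O[Si](C(C)C)(C(C)C)C(C)C)c2c1OC(C)(C)C=C2 | intermediate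
6 | 8-[(E)-2-iodoethenyl]-2,2-dimethyl-5-(TIPS-oxy)-2H-chromene | I/C=C/c1ccc(O[Si](C(C)C)(C(C)C)C(C)C)c2c1OC(C)(C)C=C2 | intermediate
7 | 2,4,6-trihydroxybenzaldehyde | O=Cc1c(O)cc(O)cc1O | starting material
8 | 2,4,6-trihydroxy-3-(3-methylbut-2-en-1-yl)benzaldehyde | O=Cc1c(O)cc(O)c(CC=C(C)C)c1O | intermediate
9 | 2,6-dihydroxy-3-(3-methylbut-2-en-1-yl)-4-(TIPS-oxy)benzaldehyde | O=Cc1c(O)cc(O[Si](C(C)C)(C(C)C)C(C)C)c(CC=C(C)C)c1O | intermediate
10 | 6-{[(E)-2-(2,2-dimethyl-5-(TIPS-oxy)-2H-chromen-8-yl)ethenyl]oxy}-2-hydroxy-3-(3-methylbut-2-en-1-yl)-4-(TIPS-oxy)benzaldehyde | O=Cc1c(O/C=C/c2ccc(O[Si](C(C)C)(C(C)C)C(C)C)c3c2OC(C)(C)C=C3)cc(O[Si](C(C)C)(C(C)C)C(C)C)c(CC=C(C)C)c1O | intermediate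
11 | 6-{[(E)-2-(2,2-dimethyl-5-(TIPS-oxy)-2H-chromen-8-yl)ethenyl]oxy}-2-methoxy-3-(3-methylbut-2-en-1-yl)-4-(TIPS-oxy)benzaldehyde | O=Cc1c(O/C=C/c2ccc(O[Si](C(C)C)(C(C)C)C(C)C)c3c2OC(C)(C)C=C3)cc(O[Si](C(C)C)(C(C)C)C(C)C)c(CC=C(C)C)c1OC | intermediate
12 | [6-{[(E)-2-(2,2-dimethyl-5-(TIPS-oxy)-2H-chromen-8-yl)ethenyl]oxy}-2-methoxy-3-(3-methylbut-2-en-1-yl)-4-(TIPS-oxy)phenyl]methanol | OCc1c(O/C=C/c2ccc(O[Si](C(C)C)(C(C)C)C(C)C)c3c2OC(C)(C)C=C3)cc(O[Si](C(C)C)(C(C)C)C(C)C)c(CC=C(C)C)c1OC | intermediate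
13 | 5-{[(E)-2-(5-hydroxy-2,2-dimethyl-2H-chromen-8-yl)ethenyl]oxy}-4-(hydroxymethyl)-3-methoxy-2-(3-methylbut-2-en-1-yl)phenol | OCc1c(O/C=C/c2ccc(O)c3c2OC(C)(C)C=C3)cc(O)c(CC=C(C)C)c1OC | intermediate
14 | 5-{[(E)-2-(5-hydroxy-2,2-dimethyl-2H-chromen-8-yl)ethenyl]oxy}-3-methoxy-4-methylidene-2-(3-methylbut-2-en-1-yl)cyclohexa-2,5-dien-1-one (A-ring p-quinone methide) | C=C1C(OC)=C(CC=C(C)C)C(=O)C=C1O/C=C/c1ccc(O)c2c1OC(C)(C)C=C2 | intermediate (not isolated)
15 | 3-(5-hydroxy-2,2-dimethyl-2H-chromen-8-yl)-5-methoxy-6-(3-methylbut-2-en-1-yl)-4H-chromen-7-ol | COc1c(CC=C(C)C)c(O)cc2OC=C(Cc12)c1ccc(O)c2c1OC(C)(C)C=C2 | intermediate (not isolated)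
16 | 8-[7-hydroxy-5-methoxy-6-(3-methylbut-2-en-1-yl)-2H-chromen-3(4H)-ylidene]-2,2-dimethyl-2H-chromen-5(8H)-one (B-ring p-quinone methide) | COc1c(CC=C(C)C)c(O)cc2OCC(Cc12)=C1C=CC(=O)C2=C1OC(C)(C)C=C2 | intermediate (not isolated)
17 | (3R)-3-(5-hydroxy-2,2-dimethyl-2H-chromen-8-yl)-5-methoxy-6-(3-methylbut-2-en-1-yl)-3,4-dihydro-2H-chromen-7-ol | COc1c(CC=C(C)C)c(O)cc2c1C[C@H](c1ccc(O)c3c1OC(C)(C)C=C3)CO2 | target

**Count and risks**
Total steps: 11. Longest linear sequence: 9 (steps 1–4, then 7–11).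

Steps most likely to fail:

1. Step 11 (Proposed new method). The first quinone methide may be captured by a second molecule before ring closure. C-protonation of the enol ether may open a Friedel–Crafts closure to a five-membered ring. Hydride may be delivered through the oxocarbenium channel or with poor facial control, which lowers the enantiomeric purity. Acid-mediated transfer hydrogenation of the o-hydroxystyrene unit of the B-ring pyran is also possible. The fallback uses known reaction types only, sets out from 11 and comes back at 17. Mild aqueous acid (PPTS, THF/H2O) hydrolyses the aryl enol ether of 11 to 2-hydroxy-6-methoxy-5-(3-methylbut-2-en-1-yl)-4-(TIPS-oxy)benzaldehyde F1 and [2,2-dimethyl-5-(TIPS-oxy)-2H-chromen-8-yl]acetaldehyde F2. NaBH4 reduces F1 to 2-(hydroxymethyl)-3-methoxy-4-(3-methylbut-2-en-1-yl)-5-(TIPS-oxy)phenol F3. F3 and F2 are then joined in an aminocatalytic formal [4+2] reaction (diphenylprolinol trimethylsilyl ether, benzoic acid, CHCl3): the enamine of F2 adds to the o-quinone methide released from F3 and the phenol closes the hemiacetal, giving (3R)-3-[2,2-dimethyl-5-(TIPS-oxy)-2H-chromen-8-yl]-5-methoxy-6-(3-methylbut-2-en-1-yl)-7-(TIPS-oxy)chroman-2-ol F4, with C3 set by the amine catalyst (the catalyst antipode that gives 3R is used). Et3SiH/BF3·OEt2 at −78 °C reduces the lactol to the bis-silyl isoflavan F5, and TBAF gives 17.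

2. Step 7. O-vinylation may occur at the more hindered hydroxyl or at both hydroxyls. The fallback sets out from 7 and comes back at 10. TIPSCl/imidazole silylates the 4-OH of 7 to 2,6-dihydroxy-4-(TIPS-oxy)benzaldehyde F6, whose two hydroxyls are equivalent. The same copper-catalysed coupling with 6 can then give only one mono-ether, 6-{[(E)-2-(2,2-dimethyl-5-(TIPS-oxy)-2H-chromen-8-yl)ethenyl]oxy}-2-hydroxy-4-(TIPS-oxy)benzaldehyde F7. Pd(PPh3)4 with tert-butyl 2-methylbut-3-en-2-yl carbonate converts the remaining hydroxyl into the 1,1-dimethylallyl ether F8. Heating (aromatic Claisen rearrangement to the only free ortho position) gives 10.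

3. Step 5. O-alkylation and multiple C-alkylation of the ambident phloroglucinol anion may outrun mono-C-prenylation. The fallback sets out from 7 and comes back at 8. Pd-catalysed O-(1,1-dimethylallyl)ation (tert-butyl 2-methylbut-3-en-2-yl carbonate, Pd(PPh3)4) at the most acidic, non-hydrogen-bonded 4-OH gives 2,6-dihydroxy-4-[(2-methylbut-3-en-2-yl)oxy]benzaldehyde F9. Thermal aromatic Claisen rearrangement to either of the two equivalent ortho positions gives 8.

**Further compounds**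
F1 | step 11 | 2-hydroxy-6-methoxy-5-(3-methylbut-2-en-1-yl)-4-(TIPS-oxy)benzaldehyde | O=Cc1c(O)cc(O[Si](C(C)C)(C(C)C)C(C)C)c(CC=C(C)C)c1OC
F2 | step 11 | [2,2-dimethyl-5-(TIPS-oxy)-2H-chromen-8-yl]acetaldehyde | O=CCc1ccc(O[Si](C(C)C)(C(C)C)C(C)C)c2c1OC(C)(C)C=C2
F3 | step 11 | 2-(hydroxymethyl)-3-methoxy-4-(3-methylbut-2-en-1-yl)-5-(TIPS-oxy)phenol | OCc1c(O)cc(O[Si](C(C)C)(C(C)C)C(C)C)c(CC=C(C)C)c1OC
F4 | step 11 | (3R)-3-[2,2-dimethyl-5-(TIPS-oxy)-2H-chromen-8-yl]-5-methoxy-6-(3-methylbut-2-en-1-yl)-7-(TIPS-oxy)chroman-2-ol | COc1c(CC=C(C)C)c(O[Si](C(C)C)(C(C)C)C(C)C)cc2c1C[C@H](c1ccc(O[Si](C(C)C)(C(C)C)C(C)C)c3c1OC(C)(C)C=C3)C(O)O2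
F5 | step 11 | (3R)-3-[2,2-dimethyl-5-(TIPS-oxy)-2H-chromen-8-yl]-5-methoxy-6-(3-methylbut-2-en-1-yl)-7-(TIPS-oxy)chroman | COc1c(CC=C(C)C)c(O[Si](C(C)C)(C(C)C)C(C)C)cc2c1C[C@H](c1ccc(O[Si](C(C)C)(C(C)C)C(C)C)c3c1OC(C)(C)C=C3)CO2
F6 | step 7 | 2,6-dihydroxy-4-(TIPS-oxy)benzaldehyde | O=Cc1c(O)cc(O[Si](C(C)C)(C(C)C)C(C)C)cc1O
F7 | step 7 | 6-{[(E)-2-(2,2-dimethyl-5-(TIPS-oxy)-2H-chromen-8-yl)ethenyl]oxy}-2-hydroxy-4-(TIPS-oxy)benzaldehyde | O=Cc1c(O/C=C/c2ccc(O[Si](C(C)C)(C(C)C)C(C)C)c3c2OC(C)(C)C=C3)cc(O[Si](C(C)C)(C(C)C)C(C)C)cc1O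
F8 | step 7 | 6-{[(E)-2-(2,2-dimethyl-5-(TIPS-oxy)-2H-chromen-8-yl)ethenyl]oxy}-2-[(2-methylbut-3-en-2-yl)oxy]-4-(TIPS-oxy)benzaldehyde | O=Cc1c(O/C=C/c2ccc(O[Si](C(C)C)(C(C)C)C(C)C)c3c2OC(C)(C)C=C3)cc(O[Si](C(C)C)(C(C)C)C(C)C)cc1OC(C)(C)C=C
F9 | step 5 | 2,6-dihydroxy-4-[(2-methylbut-3-en-2-yl)oxy]benzaldehyde | O=Cc1c(O)cc(OC(C)(C)C=C)cc1O
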